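Compound numbers are those of the step list and the compound table at the end.

## The problem

Target 18 is a benzophenone in which a 2-hydroxy-4,6-dimethoxyphenyl ring (ring A) is joined through the carbonyl carbon to C5 of a 7-hydroxy-2,2-dimethyl-2H-chromene, made of benzo ring B (C4a, C5 to C8, C8a) and pyran ring C (O1, C2, C3, C4, C4a, C8a). The molecule has no stereocenter, so the task is one of regiochemistry alone; the only stereocenter met on the way, the carbinol carbon of 16, is formed as a racemate, has nothing to control and is erased by oxidation. Ring B is the difficult part: the acyl-bearing C5 is meta to both oxygens (O1 on C8a, the hydroxyl on C7), so no electrophilic acylation can reach it. The carbon that carries C4 (C4a) must be the one next to C5 and not the one between the two oxygens, which is where condensation of a 3,5-dioxygenated aryl ketone with an enal would tend to go. The ketone has three ortho substituents around it and must therefore be made from a small, reactive pair of partners. The styrene-like C3=C4 bond of ring C rules out hydrogenolysis and strong acid, and the two aryl methyl ethers, one of them ortho to the carbonyl and easily cleaved by boron trihalides, must survive while two phenols are set free. The enabling feature is that C4a and C8a are neighbours carrying C4 and O1, the two atoms of an aldehyde carbonyl, so an aryne across C4a–C8a can take up the C=O of 3-methylbut-2-enal 8, whose dimethyl-substituted alkene end then closes ring C. A bromine on the adjacent C5 directs that addition and afterwards becomes the acyl-bearing carbon.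

## Retrosynthesis

**18 from 17.** No skeletal bond is cut; the two phenols of 18 are masked in 17 as methoxymethyl ethers. This acetal is preferred to its neighbours: benzyl ethers would need a hydrogenolysis that reduces C3=C4, silyl ethers would not survive the fluoride of the key step, and a methyl ether on O7 could not be told apart from the ring A methyl ethers. The forward step asks only for mild protic acid that leaves the methyl ethers and the chromene alone.

**17 from 12 and 14 by way of 16.** The bond between C5 and the carbonyl carbon is cut, and the ketone is taken back to the diaryl carbinol 16. The neighbouring cut, between the carbonyl carbon and ring A, would need ring A as a nucleophile, whereas ring A is commercially available as aldehyde 13 with all three oxygens and the carbonyl carbon in place. An aldehyde is chosen over an acid derivative because the carbonyl of ring A is flanked by two ortho substituents and the smallest electrophile is wanted. The precursors are bromochromene 12, whose bromine becomes lithium in 15, and aldehyde 14, one protection step from 13. The forward reaction needs a halogen–metal exchange faster than any deprotonation, addition to a hindered aldehyde, and a buffered oxidation.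

**12 from 7 and 8 (key disconnection).** Three bonds are cut: C8a–O1, C4a–C4 and O1–C2. Going backwards, ring C opens to the ortho-quinone methide 11, which closes to benzoxete 10, which falls apart into aryne 9 and aldehyde 8. A phenol-based chromene synthesis on a 3-bromo-5-alkoxyphenol would have to choose between the ortho carbon beside bromine and the more electron-rich one beside the alkoxy group, and the wrong one is favoured. In the aryne cut both positions are fixed by where silicon and triflate sit in 7, and the orientation is fixed by the bromine. The precursor 7 is a simple tetrasubstituted benzene and 8 is commercial. The forward step must bond oxygen to the aryne carbon remote from bromine.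

**7 from 1 by way of 4, 3 and 2.** The C–Si and O–S bonds of 7 are cut back to the silyl ether 4 of dibromophenol 3, by way of 5 and 6. The two C–Br bonds go back to 2, and the acetal goes back to hydroquinone 1. The symmetry of 3 is the argument for this order: its two bromines are equivalent, so exchanging either one, moving silicon from oxygen to carbon and triflating the phenoxide gives a single triflate, and the bromine that stays is the one needed in 12. The para relation of the two oxygens of 1 becomes the para relation of C4a and C7. The forward steps need acid-free bromination ortho to the free hydroxyl only, and exactly one halogen–metal exchange.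

**14 from 13.** Only the O–C bond of the acetal is cut. Masking the chelated phenol of 13 keeps it from quenching aryllithium 15, and the same acid removes both acetals at the end.

## Roads not taken

Alternative 1: The cut is made at C5–C(=O) and C4a–C4 together. The partners are 1-iodo-2,4-bis(methoxymethoxy)benzene A1, 2,4-dimethoxy-6-(methoxymethoxy)benzoic anhydride A2 and 2-methylbut-3-en-2-ol A3. With Pd(OAc)2, tri(2-furyl)phosphine, norbornene and Cs2CO3 (a Catellani reaction), the free ortho carbon of A1 would be acylated by A2 and the ipso carbon would be terminated by a Heck reaction with A3. The product would be [2-[(E)-3-hydroxy-3-methylbut-1-enyl]-3,5-bis(methoxymethoxy)phenyl][2,4-dimethoxy-6-(methoxymethoxy)phenyl]methanone A4. Acid would then remove the acetals and close ring C by ionisation of the tertiary allylic alcohol. Its merits are that three components meet in one operation, that both ring B substituents are placed by the catalytic cycle, and that the whole route would be some three or four steps shorter than the chosen one. Its weak points lie in the acyl donor and in the last step. Ortho-acylation of this kind is established for simple acyl donors, whereas A2 has two ortho oxygens and an electron-rich carbonyl into which the palladacycle would have to insert, and half of the ring A acid is lost as carboxylate. The E-alkene of A4 can close only after ionisation, under conditions that can also dehydrate it to a diene. On step count this road is better. The chosen plan sets against it that each of its steps belongs to a known reaction class on this kind of substrate, and that its regiochemistry does not rest on the turnover of a crowded catalytic cycle.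

Alternative 2: The cut is made on both sides of the carbonyl carbon. Phloroglucinol A5 and aldehyde 8 would give 2,2-dimethyl-2H-chromene-5,7-diol A6. Silylation at O7 and triflation at O5 would give 2,2-dimethyl-7-(triisopropylsilyloxy)-2H-chromen-5-yl trifluoromethanesulfonate A7. Pd(PPh3)4 with LiCl would then join A7, carbon monoxide A8 and tributyl[2,4-dimethoxy-6-(methoxymethoxy)phenyl]stannane A9 in a carbonylative Stille coupling. The product would be [2,4-dimethoxy-6-(methoxymethoxy)phenyl][2,2-dimethyl-7-(triisopropylsilyloxy)-2H-chromen-5-yl]methanone A10, and removal of the silyl and acetal groups of A10 would give 18. Its merits are that the chromene is made from a symmetric triphenol, so ring fusion has no regiochemical question, and that the ketone appears at the right oxidation level without a redox step. Its weak points begin with the two hydroxyls of A6, which are electronically alike and differ only by the peri hydrogen at C4; a wrong or incomplete differentiation gives the 7-acyl isomer. Transmetalation of a stannane with two ortho oxygens is slow, which invites reduction of the triflate or loss of tin by protonation, A9 itself needs a regioselective metalation of ring A, and tin residues must be removed from a phenolic product. The step count is about the same, and this road is better in avoiding the carbinol oxidation. The chosen plan sets against it that the oxygen and the acyl handle of ring B are placed by construction and not by a selection between two similar phenols.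

Alternative 3: The cut is made at C3–C4 and O1–C2. The partners are methyl 5-[(tert-butyldimethylsilyl)oxy]-2-formyl-3-hydroxybenzoate A11 and (2-methylprop-1-enyl)boronic acid A12, with dibenzylamine A13 as mediator. The iminium formed from A11 and A13 would take up the alkenyl group of A12, the amine would leave to give a vinyl ortho-quinone methide, and oxa-6π closure would give methyl 7-[(tert-butyldimethylsilyl)oxy]-2,2-dimethyl-2H-chromene-5-carboxylate A14. Its merits are that the ring closure is the same as in the chosen plan but is reached without an aryne, and that the regiochemistry is written into A11, which is at least as secure as aryne polarisation. Its weak points are in the supply of A11 and in the C5 handle. A11 needs a formylation between the ester and a hydroxyl of a 3,5-dihydroxybenzoate and a selective silylation of one of two phenols. The ester of A14 must be reduced and reoxidised or otherwise adjusted before the ketone can be made, and ring A must then be the nucleophile, so commercial aldehyde 13 cannot be used as it is. This road is equal or better in the certainty of the ring-forming step, and about two steps longer. The chosen plan sets against it that its bromine serves twice, first to steer the aryne addition and then as the site of lithiation.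

Key step: step 5

## Route

Remark on the chemistry: the target has no stereocenter; carbinol 16 is formed as a racemate and its stereocenter is removed in step 8.

Step 1
Reactants: 1 hydroquinone
Product: 2 4-(methoxymethoxy)phenol
Conditions: 1 (3 equiv), NaH (1.0 equiv), MOMCl (1.0 equiv), DMF, 0 °C → rt
Reagents that add atoms: chloromethyl methyl ether (MOMCl), COCCl
Why: O-alkylation of a phenoxide (Williamson-type acetal formation); the diol in excess with one equivalent of base and alkylating agent favours the monoether, and unreacted 1 is removed by aqueous extraction.

Step 2
Reactants: 2 4-(methoxymethoxy)phenol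
Product: 3 2,6-dibromo-4-(methoxymethoxy)phenol
Conditions: NBS (2.1 equiv), i-Pr2NH (0.2 equiv), CH2Cl2, 0 °C → rt
Reagents that add atoms: N-bromosuccinimide, O=C1CCC(=O)N1Br
Why: Amine-catalysed electrophilic ortho-bromination of a phenol; the free hydroxyl directs both bromines to its two ortho carbons, the para carbon is blocked, and the buffered medium releases no HBr that could cleave the acetal.

Step 3
Reactants: 3 2,6-dibromo-4-(methoxymethoxy)phenol
Product: 4 [2,6-dibromo-4-(methoxymethoxy)phenoxy]trimethylsilane
Conditions: HMDS (1.5 equiv), THF, 65 °C; evaporate
Reagents that add atoms: hexamethyldisilazane, C[Si](C)(C)N[Si](C)(C)C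
Why: O-silylation of a phenol with a disilazane; ammonia is the only by-product, so the moisture-sensitive silyl ether can be carried on after evaporation.

Step 4
Reactants: 4 [2,6-dibromo-4-(methoxymethoxy)phenoxy]trimethylsilane
Product: 7 2-bromo-4-(methoxymethoxy)-6-(trimethylsilyl)phenyl trifluoromethanesulfonate, via aryllithium 5 (not isolated), via lithium phenoxide 6 (not isolated)
Conditions: n-BuLi (1.05 equiv), THF, −78 °C; then Tf2O (1.2 equiv), −78 → 0 °C
Reagents that add atoms: trifluoromethanesulfonic anhydride, O=S(=O)(OS(=O)(=O)C(F)(F)F)C(F)(F)F
Why: Bromine–lithium exchange at one of two equivalent bromines is followed by an anionic 1,3 oxygen-to-carbon silyl shift (retro-Brook rearrangement) driven by phenoxide formation; O-triflation of 6 then gives the ortho-silylaryl triflate, the standard route from ortho-bromophenols to such aryne precursors.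

Step 5
Reactants: 7 2-bromo-4-(methoxymethoxy)-6-(trimethylsilyl)phenyl trifluoromethanesulfonate; 8 3-methylbut-2-enal
Product: 12 5-bromo-7-(methoxymethoxy)-2,2-dimethyl-2H-chromene, via aryne 9 (not isolated), via benzoxete 10 (not isolated), via ortho-quinone methide 11 (not isolated)
Conditions: 8 (3 equiv), CsF (3 equiv), MeCN, rt → 50 °C
Reagents that add atoms: none
Why: Fluoride attacks silicon of 7 and triflate leaves, releasing aryne 9 (fluoride-induced 1,2-elimination of an ortho-silylaryl triflate). The bromine beside the triple bond stabilises negative charge on the carbon next to it and shields that carbon, so the carbonyl oxygen of 8 bonds to the remote aryne carbon (C8a–O1) and the aryl anion then closes on the carbonyl carbon (C4a–C4), a stepwise formal [2+2] cycloaddition that gives the four-membered benzoxete 10. Strain-driven 4π electrocyclic ring opening of 10 gives the vinyl ortho-quinone methide 11, and a thermal disrotatory oxa-6π electrocyclisation forms O1–C2 and the six-membered ring C, with recovery of the aromaticity of ring B as driving force. The closest known reaction type is the fluoride-mediated union of arynes with α,β-unsaturated aldehydes to 2H-chromenes, which passes through the same three events. No stereocenter is created: C2 carries two methyl groups, and the stereocenter of 10 is lost on ring opening. The selectivity needed is the orientation of the C=O addition; the bromine at C3 of the aryne secures it, and the methoxymethoxy group two positions further from the triple bond exerts only a weak bias. The enal is used in excess so that carbonyl capture outruns self-reaction of the aryne.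

Step 6
Reactants: 13 2-hydroxy-4,6-dimethoxybenzaldehyde
Product: 14 2,4-dimethoxy-6-(methoxymethoxy)benzaldehyde
Conditions: NaH (1.2 equiv), MOMCl (1.3 equiv), DMF, 0 °C → rt
Reagents that add atoms: chloromethyl methyl ether (MOMCl), COCCl
Why: O-alkylation of the sodium phenoxide (acetal protection); full deprotonation overcomes the hydrogen bond to the aldehyde, and the masked phenol can no longer quench the aryllithium of step 7.

Step 7
Reactants: 12 5-bromo-7-(methoxymethoxy)-2,2-dimethyl-2H-chromene; 14 2,4-dimethoxy-6-(methoxymethoxy)benzaldehyde
Product: 16 (rac)-[2,4-dimethoxy-6-(methoxymethoxy)phenyl][7-(methoxymethoxy)-2,2-dimethyl-2H-chromen-5-yl]methanol, via chromenyllithium 15 (not isolated)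
Conditions: n-BuLi (1.05 equiv), THF, −78 °C; then 14, −78 → 0 °C; aq. NH4Cl
Reagents that add atoms: none
Why: Bromine–lithium exchange at −78 °C is faster than deprotonation next to the acetal, and aryllithium 15 undergoes 1,2-addition to the non-enolisable aldehyde 14; the carbinol stereocenter forms without control and is removed in step 8.

Step 8
Reactants: 16 (rac)-[2,4-dimethoxy-6-(methoxymethoxy)phenyl][7-(methoxymethoxy)-2,2-dimethyl-2H-chromen-5-yl]methanol
Product: 17 [2,4-dimethoxy-6-(methoxymethoxy)phenyl][7-(methoxymethoxy)-2,2-dimethyl-2H-chromen-5-yl]methanone
Conditions: Dess–Martin periodinane (1.3 equiv), NaHCO3, CH2Cl2, 0 °C → rt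
Reagents that add atoms: none
Why: Dess–Martin oxidation of a doubly benzylic secondary alcohol; the bicarbonate buffer keeps the electron-rich diaryl carbinol from ionising and spares the acetals, and the chromene double bond is inert to the periodinane.

Step 9
Reactants: 17 [2,4-dimethoxy-6-(methoxymethoxy)phenyl][7-(methoxymethoxy)-2,2-dimethyl-2H-chromen-5-yl]methanone
Product: 18 (2-hydroxy-4,6-dimethoxyphenyl)(7-hydroxy-2,2-dimethyl-2H-chromen-5-yl)methanone
Conditions: 3 M aq. HCl, MeOH, 45 °C
Reagents that add atoms: none
Why: Acid-catalysed acetal exchange with methanol removes both methoxymethyl groups; aryl methyl ethers are inert to dilute protic acid, and dilute acid at moderate temperature is commonly tolerated by 2,2-dimethyl-2H-chromenes.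

## Compound list

1 | hydroquinone (benzene-1,4-diol) | Oc1ccc(O)cc1 | starting material
2 | 4-(methoxymethoxy)phenol | COCOc1ccc(O)cc1 | intermediate
3 | 2,6-dibromo-4-(methoxymethoxy)phenol | COCOc1cc(Br)c(O)c(Br)c1 | intermediate
4 | [2,6-dibromo-4-(methoxymethoxy)phenoxy]trimethylsilane | COCOc1cc(Br)c(O[Si](C)(C)C)c(Br)c1 | intermediate
5 | [3-bromo-5-(methoxymethoxy)-2-(trimethylsilyloxy)phenyl]lithium | [Li]c1cc(OCOC)cc(Br)c1O[Si](C)(C)C | intermediate
6 | lithium 2-bromo-4-(methoxymethoxy)-6-(trimethylsilyl)phenolate | [Li+].[O-]c1c(Br)cc(OCOC)cc1[Si](C)(C)C | intermediate
7 | 2-bromo-4-(methoxymethoxy)-6-(trimethylsilyl)phenyl trifluoromethanesulfonate | COCOc1cc(Br)c(OS(=O)(=O)C(F)(F)F)c([Si](C)(C)C)c1 | intermediate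
8 | 3-methylbut-2-enal | CC(C)=CC=O | starting material
9 | 3-bromo-5-(methoxymethoxy)benzyne (3-bromo-5-(methoxymethoxy)-1,2-didehydrobenzene) | COCOC1=CC#CC(Br)=C1 | intermediate
10 | (rac)-3-bromo-5-(methoxymethoxy)-2-(2-methylprop-1-enyl)-2H-benzo[b]oxete | COCOc1cc(Br)c2C(C=C(C)C)Oc2c1 | intermediate
11 | (6E)-5-bromo-3-(methoxymethoxy)-6-(3-methylbut-2-enylidene)cyclohexa-2,4-dien-1-one | O=C1C=C(OCOC)C=C(Br)/C1=C/C=C(C)C | intermediate
12 | 5-bromo-7-(methoxymethoxy)-2,2-dimethyl-2H-chromene | COCOc1cc(Br)c2C=CC(C)(C)Oc2c1 | intermediate
13 | 2-hydroxy-4,6-dimethoxybenzaldehyde | COc1cc(O)c(C=O)c(OC)c1 | starting material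
14 | 2,4-dimethoxy-6-(methoxymethoxy)benzaldehyde | COCOc1cc(OC)cc(OC)c1C=O | intermediate
15 | [7-(methoxymethoxy)-2,2-dimethyl-2H-chromen-5-yl]lithium | [Li]c1cc(OCOC)cc2OC(C)(C)C=Cc12 | intermediate
16 | (rac)-[2,4-dimethoxy-6-(methoxymethoxy)phenyl][7-(methoxymethoxy)-2,2-dimethyl-2H-chromen-5-yl]methanol | COCOc1cc(OC)cc(OC)c1C(O)c1cc(OCOC)cc2OC(C)(C)C=Cc12 | intermediate
17 | [2,4-dimethoxy-6-(methoxymethoxy)phenyl][7-(methoxymethoxy)-2,2-dimethyl-2H-chromen-5-yl]methanone | COCOc1cc(OC)cc(OC)c1C(=O)c1cc(OCOC)cc2OC(C)(C)C=Cc12 | intermediate
18 | (2-hydroxy-4,6-dimethoxyphenyl)(7-hydroxy-2,2-dimethyl-2H-chromen-5-yl)methanone | COc1cc(O)c(C(=O)c2cc(O)cc3c2C=CC(C)(C)O3)c(OC)c1 | target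

## Step count and risks

Total step count: 9. Longest linear sequence: 8 (steps 1 to 5, then 7 to 9); step 6 is a one-step side branch.

**Step 5 (key step).** The aryne may be consumed by paths other than carbonyl capture: an ene reaction with the allylic C–H bonds of the enal, addition of a second aryne to the first adduct, or fluoride-induced self-condensation of the enal. Any of these lowers the throughput without changing the regiochemistry. The fallback sets out from 7 and comes back to the route at 12. The aryne is generated from 7 with CsF in DMF, which as solvent outcompetes every other trap and adds through the same oxygen-to-remote-carbon [2+2] event. Aqueous work-up hydrolyses the adduct to 2-bromo-6-hydroxy-4-(methoxymethoxy)benzaldehyde F1. Heating F1 with (2-methylprop-1-enyl)boronic acid A12 and dibenzylamine A13 then builds ring C by amine-mediated alkenyl transfer, elimination and oxa-6π closure, giving 12.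

**Step 4.** Exchange may go on to the second bromine, butyllithium may attack silicon instead of bromine, or the phenoxide with two ortho substituents may be triflated incompletely. The fallback sets out from 2 and comes back to the route at 7, and it introduces silicon before the second bromine. Amine-catalysed monobromination of 2 with one equivalent of NBS ortho to the hydroxyl gives 2-bromo-4-(methoxymethoxy)phenol F2, and silylation of F2 with HMDS gives [2-bromo-4-(methoxymethoxy)phenoxy]trimethylsilane F3. Bromine–lithium exchange of F3 with n-BuLi, retro-Brook shift and aqueous NH4Cl work-up give 4-(methoxymethoxy)-2-(trimethylsilyl)phenol F4, now with no second bromine to compete. Amine-catalysed bromination of F4 with NBS at the one free ortho carbon gives 2-bromo-4-(methoxymethoxy)-6-(trimethylsilyl)phenol F5, and triflation of F5 with Tf2O and pyridine gives 7.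

**Step 7.** Addition of 15 to the hindered, electron-rich aldehyde 14 may be slow enough that the aryllithium is lost by protonation. The fallback sets out from 12 and comes back to the route at 16, and it reverses the polarity of the two partners. The same exchange on 12 is quenched with DMF to give 7-(methoxymethoxy)-2,2-dimethyl-2H-chromene-5-carbaldehyde F6, an aldehyde with one ortho substituent only. Commercial 3,5-dimethoxyphenol F7 is converted with NaH and MOMCl into 1,3-dimethoxy-5-(methoxymethoxy)benzene F8. Directed ortho-lithiation of F8 with n-BuLi, between the acetal and a methoxy group, gives [2,4-dimethoxy-6-(methoxymethoxy)phenyl]lithium F9; this site is favoured by the stronger coordination of the acetal and by its twofold statistical weight, and the site between the two methoxy groups is the competitor to watch. Addition of F9 to F6 gives carbinol 16.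

**Step 9.** Acid may hydrate or open the chromene at C3=C4 before the acetal on O7, which has no neighbouring carbonyl to assist, is fully removed. The fallback sets out from 17 and comes back to the route at 18, and it exchanges the acetals instead of solvolysing them. TMSOTf with 2,2'-bipyridyl in CH2Cl2 at 0 °C converts both aryl methoxymethyl ethers into silyl ethers under buffered, non-protic conditions, which gives [2,4-dimethoxy-6-(trimethylsilyloxy)phenyl][2,2-dimethyl-7-(trimethylsilyloxy)-2H-chromen-5-yl]methanone F10. Water in the presence of K2CO3 then hydrolyses F10 to 18.

## Further compounds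

F1 | step 5 | 2-bromo-6-hydroxy-4-(methoxymethoxy)benzaldehyde | O=Cc1c(O)cc(OCOC)cc1Br
F2 | step 4 | 2-bromo-4-(methoxymethoxy)phenol | COCOc1ccc(O)c(Br)c1
F3 | step 4 | [2-bromo-4-(methoxymethoxy)phenoxy]trimethylsilane | COCOc1ccc(O[Si](C)(C)C)c(Br)c1
F4 | step 4 | 4-(methoxymethoxy)-2-(trimethylsilyl)phenol | COCOc1ccc(O)c([Si](C)(C)C)c1
F5 | step 4 | 2-bromo-4-(methoxymethoxy)-6-(trimethylsilyl)phenol | COCOc1cc(Br)c(O)c([Si](C)(C)C)c1
F6 | step 7 | 7-(methoxymethoxy)-2,2-dimethyl-2H-chromene-5-carbaldehyde | COCOc1cc(C=O)c2C=CC(C)(C)Oc2c1
F7 | step 7 | 3,5-dimethoxyphenol | COc1cc(O)cc(OC)c1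
F8 | step 7 | 1,3-dimethoxy-5-(methoxymethoxy)benzene | COCOc1cc(OC)cc(OC)c1
F9 | step 7 | [2,4-dimethoxy-6-(methoxymethoxy)phenyl]lithium | [Li]c1c(OC)cc(OC)cc1OCOC
F10 | step 9 | [2,4-dimethoxy-6-(trimethylsilyloxy)phenyl][2,2-dimethyl-7-(trimethylsilyloxy)-2H-chromen-5-yl]methanone | COc1cc(OC)c(C(=O)c2cc(O[Si](C)(C)C)cc3OC(C)(C)C=Cc23)c(O[Si](C)(C)C)c1
A1 | alternative 1 | 1-iodo-2,4-bis(methoxymethoxy)benzene | COCOc1ccc(I)c(OCOC)c1
A2 | alternative 1 | 2,4-dimethoxy-6-(methoxymethoxy)benzoic anhydride | COCOc1cc(OC)cc(OC)c1C(=O)OC(=O)c1c(OC)cc(OC)cc1OCOC
A3 | alternative 1 | 2-methylbut-3-en-2-ol | CC(C)(O)C=C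
A4 | alternative 1 | [2-[(E)-3-hydroxy-3-methylbut-1-enyl]-3,5-bis(methoxymethoxy)phenyl][2,4-dimethoxy-6-(methoxymethoxy)phenyl]methanone | COCOc1cc(OC)cc(OC)c1C(=O)c1cc(OCOC)cc(OCOC)c1/C=C/C(C)(C)O
A5 | alternative 2 | phloroglucinol (benzene-1,3,5-triol) | Oc1cc(O)cc(O)c1
A6 | alternative 2 | 2,2-dimethyl-2H-chromene-5,7-diol | CC1(C)C=Cc2c(O)cc(O)cc2O1
A7 | alternative 2 | 2,2-dimethyl-7-(triisopropylsilyloxy)-2H-chromen-5-yl trifluoromethanesulfonate | CC(C)[Si](Oc1cc(OS(=O)(=O)C(F)(F)F)c2C=CC(C)(C)Oc2c1)(C(C)C)C(C)C
A8 | alternative 2 | carbon monoxide | [C-]#[O+]
A9 | alternative 2 | tributyl[2,4-dimethoxy-6-(methoxymethoxy)phenyl]stannane | CCCC[Sn](CCCC)(CCCC)c1c(OC)cc(OC)cc1OCOC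
A10 | alternative 2 | [2,4-dimethoxy-6-(methoxymethoxy)phenyl][2,2-dimethyl-7-(triisopropylsilyloxy)-2H-chromen-5-yl]methanone | COCOc1cc(OC)cc(OC)c1C(=O)c1cc(O[Si](C(C)C)(C(C)C)C(C)C)cc2OC(C)(C)C=Cc12
A11 | alternative 3 | methyl 5-[(tert-butyldimethylsilyl)oxy]-2-formyl-3-hydroxybenzoate | COC(=O)c1cc(O[Si](C)(C)C(C)(C)C)cc(O)c1C=O
A12 | alternative 3 | (2-methylprop-1-enyl)boronic acid | CC(C)=CB(O)O
A13 | alternative 3 | dibenzylamine | C(NCc1ccccc1)c1ccccc1
A14 | alternative 3 | methyl 7-[(tert-butyldimethylsilyl)oxy]-2,2-dimethyl-2H-chromene-5-carboxylate | COC(=O)c1cc(O[Si](C)(C)C(C)(C)C)cc2OC(C)(C)C=Cc12
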